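**Plan**
- Retrosynthesis: after removal of the tert-butyl ester and the acetate, the hydroxycyclopentenone is cut at the ring bonds C1–C5 and C3–C4 and at the CH2–CH= bond of the pentenyl chain. This gives a vinyl ketone (from azelaic acid), a (Z)-butenyl cuprate and a β-sulfinyl acryloylsilane.
- Enabling feature: with the ring numbered C1 (ketone), C2=C3, C4 (oxygen-bearing quaternary carbon) and C5 (pentenyl methine), C5 sits between the C1 carbonyl and the C4 carbinol. It is therefore the enolate carbon of a C4 ketone that is acylated at C1, after which C3 captures the ketone.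
- Forward: the two carbonyl fragments take three steps each and the cuprate one; a single operation then joins the pentenyl chain and closes the only ring (C1–C5 first, C3–C4 second). Fluoride unveils the enone, and acetylation and ester cleavage finish the route.
- Stereochemistry: the Z-alkene comes from syn-carbocupration of acetylene. The C4/C5 relative configuration comes from the ring closure (ester chain trans to pentenyl). The absolute configuration comes from an enantiopure p-tolylsulfinyl group (from a menthyl sulfinate), which is excised when C2=C3 is formed.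

Key step: step 8

Assumption: the sulfinate enantiomer used in step 5 is taken to be the one whose sulfinyl group favours the ring configuration of the target.

**Step 1**
Reactants: 1 azelaic acid
Product: 2 9-tert-butoxy-9-oxononanoic acid
Conditions: Me2NCH(OtBu)2 (0.5 equiv), toluene, 85 °C
Reagents that add atoms: N,N-dimethylformamide di-tert-butyl acetal, CN(C)C(OC(C)(C)C)OC(C)(C)C
Why: The amide acetal transfers a tert-butyl group to a carboxylate oxygen (tert-butyl esterification by an amide acetal), and with the diacid in excess the statistical mixture is biased toward the monoester, which is separated from diacid by extraction and from diester by chromatography.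

**Step 2**
Reactants: 2 9-tert-butoxy-9-oxononanoic acid
Product: 4 tert-butyl 9-[methoxy(methyl)amino]-9-oxononanoate, via acyl imidazolide 3 (not isolated)
Conditions: CDI, CH2Cl2, rt; then MeNHOMe·HCl, rt
Reagents that add atoms: N,O-dimethylhydroxylamine hydrochloride, CNOC.Cl
Why: CDI turns the free acid into the acyl imidazolide, which the hydroxylamine attacks to give the Weinreb amide (amide coupling through an activated acyl azole) while the tert-butyl ester is untouched.

**Step 3**
Reactants: 4 tert-butyl 9-[methoxy(methyl)amino]-9-oxononanoate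
Product: 6 tert-butyl 9-oxoundec-10-enoate, via magnesium chelate 5 (not isolated)
Conditions: CH2=CHMgBr, THF, −20 → 0 °C; cannulated into cold 1 M HCl
Reagents that add atoms: vinylmagnesium bromide, C=C[Mg]Br
Why: Weinreb ketone synthesis: the Grignard reagent adds once to give a chelated tetrahedral adduct that survives until the quench, the hindered tert-butyl ester does not react at this temperature, and quenching into acid keeps the released hydroxylamine protonated so that it cannot add to the new vinyl ketone.

**Step 4**
Reactants: 7 methoxyallene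
Product: 9 tert-butyl(1-methoxypropa-1,2-dien-1-yl)dimethylsilane, via lithiomethoxyallene 8 (not isolated)
Conditions: n-BuLi, THF, −78 °C; then TBSCl, −78 °C → rt
Reagents that add atoms: tert-butyldimethylsilyl chloride, CC(C)(C)[Si](C)(C)Cl
Why: The hydrogen on the oxygen-bearing allene carbon is the most acidic, so n-BuLi gives the 1-lithio-1-methoxyallene, which is silylated on carbon (α-metalation and C-silylation of an alkoxyallene).

**Step 5**
Reactants: 9 tert-butyl(1-methoxypropa-1,2-dien-1-yl)dimethylsilane; 10 menthyl 4-methylbenzenesulfinate (enantiomer chosen for the ring configuration of 21)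
Product: 12 tert-butyl{1-methoxy-3-[(4-methylphenyl)sulfinyl]propa-1,2-dien-1-yl}dimethylsilane, via lithioallene 11 (not isolated)
Conditions: n-BuLi, THF, −78 °C; then added by cannula to 10 (1.5 equiv), THF, −78 °C; H2O
Reagents that add atoms: none
Why: With C1 blocked the second deprotonation takes place at the allene terminus, and the lithioallene displaces mentholate from sulfur with inversion (Andersen sulfoxide synthesis), which fixes the configuration at sulfur; inverse addition to excess sulfinate at −78 °C limits proton transfer from the more acidic product, and the allene axis is of no consequence because it is lost in step 6.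

**Step 6**
Reactants: 12 tert-butyl{1-methoxy-3-[(4-methylphenyl)sulfinyl]propa-1,2-dien-1-yl}dimethylsilane
Product: 13 (E)-1-[tert-butyl(dimethyl)silyl]-3-[(4-methylphenyl)sulfinyl]prop-2-en-1-one
Conditions: 0.5 M aq. H2SO4, THF, 0 °C → rt, dark
Reagents that add atoms: water, O
Why: Protonation of the enol ether at the central allene carbon gives an oxocarbenium ion that water converts into the acylsilane with loss of methanol (hydrolysis of a 1-silyl-1-alkoxyallene to an enoylsilane); a halide-free acid is used so that the sulfoxide cannot racemise, the alkene geometry is not controlled by design, and only the (E)-isomer is carried on after chromatographic removal of any (Z)-isomer.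

**Step 7**
Reactants: 14 ethyllithium; 15 acetylene
Product: 17 lithium di[(Z)-but-1-enyl]cuprate, via lithium diethylcuprate 16 (not isolated)
Conditions: CuBr·SMe2 (0.5 equiv per EtLi), Et2O, −40 °C; then HC≡CH (2 equiv per Cu), −50 → −25 °C; solution kept cold and used at once
Reagents that add atoms: CuBr·SMe2, CSC.[Cu]Br
Why: The diethylcuprate adds across acetylene in a syn fashion (carbocupration of an alkyne), so copper and ethyl end up cis and both alkenyl groups have the Z geometry that becomes the Z-alkene of the target.

**Step 8**
Reactants: 6 tert-butyl 9-oxoundec-10-enoate; 17 lithium di[(Z)-but-1-enyl]cuprate; 13 (E)-1-[tert-butyl(dimethyl)silyl]-3-[(4-methylphenyl)sulfinyl]prop-2-en-1-one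
Product: 21 tert-butyl 8-[(1R,2S,5S)-4-[tert-butyl(dimethyl)silyloxy]-1-hydroxy-2-[(4-methylphenyl)sulfinyl]-5-[(Z)-pent-2-enyl]cyclopent-3-en-1-yl]octanoate, via lithium enolate 18 (not isolated), via silyl alkoxide 19 (not isolated), via allyl anion 20 (not isolated)
Conditions: 6 added to 17 (1.05 equiv), Et2O, −78 °C; then 13 in THF, −78 → −30 °C; aq. NH4Cl; Et3N-treated silica
Reagents that add atoms: none
Why: Proposed new method: one (Z)-butenyl group of cuprate 17 adds to the terminal carbon of vinyl ketone 6 to give lithium enolate 18 (new CH2–CH bond), whose carbon adds to the acylsilane carbonyl of 13 (C1–C5) to give alkoxide 19, and migration of silicon from carbon to oxygen (Brook rearrangement) relays the charge into the sulfinyl-stabilised allyl anion 20, whose C3 terminus adds to the C4 ketone (C3–C4). The closest known reaction type is the Brook-rearrangement-mediated [3+2] annulation of β-(arylthio)acryloylsilanes with lithium enolates of alkyl methyl ketones; neither an enolate generated by cuprate addition nor a sulfinyl group in place of the thioether has been shown in it. The one ring closes by a formal 5-exo-trig addition of C3 to the C4 carbonyl, or equivalently by 3-exo-trig closure from C1 to a vinylcyclopropanolate followed by an alkoxide-accelerated 1,3-shift, both paths giving the same bonds. C5 is created in the addition to the acylsilane and C4 in the closure, where the ester chain should turn away from the pentenyl group on C5 (chain trans, hydroxyl cis), while C3 should follow from a lithium bridge between the sulfinyl oxygen and the ketone oxygen that places sulfur cis to the new hydroxyl. The absolute sense is expected from the sulfinyl group (used in whichever configuration delivers the ring stereochemistry of 21) through this chelate, on condition that the first addition is reversible so that the closure selects between the C5 epimers; whatever the level of induction, the two enantiomeric ring series are diastereomers here, and the one with the C4/C5 configuration of the target is secured by chromatography. The step needs carbonyl attack in preference to conjugate attack on the sulfinyl enone, which the aldehyde-like electrophilicity of the acylsilane, the lithium counter-ion and −78 °C should secure, and the regiochemistry of the enolate is fixed by the conjugate addition itself because no proton source is present before the acylsilane arrives.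

**Step 9**
Reactants: 21 tert-butyl 8-[(1R,2S,5S)-4-[tert-butyl(dimethyl)silyloxy]-1-hydroxy-2-[(4-methylphenyl)sulfinyl]-5-[(Z)-pent-2-enyl]cyclopent-3-en-1-yl]octanoate
Product: 23 tert-butyl 8-[(1S,5S)-1-hydroxy-4-oxo-5-[(Z)-pent-2-enyl]cyclopent-2-en-1-yl]octanoate, via ammonium enolate 22 (not isolated)
Conditions: Bu4NF (1.1 equiv), THF, −20 → 0 °C; AcOH (1.1 equiv) quench
Reagents that add atoms: none
Why: Fluoride cleaves the silyl enol ether to the C1 enolate, which expels p-toluenesulfenate from C3 (E1cB, the retro-Michael fragmentation of β-sulfinyl carbonyl compounds), so that C2=C3 is formed and the C3 and sulfur stereocentres are erased while C4 and C5 are untouched and the tertiary hydroxyl, a poor leaving group, stays.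

**Step 10**
Reactants: 23 tert-butyl 8-[(1S,5S)-1-hydroxy-4-oxo-5-[(Z)-pent-2-enyl]cyclopent-2-en-1-yl]octanoate
Product: 24 tert-butyl 8-[(1S,5S)-1-acetoxy-4-oxo-5-[(Z)-pent-2-enyl]cyclopent-2-en-1-yl]octanoate
Conditions: Ac2O, Sc(OTf)3 (2 mol %), MeCN, −20 °C
Reagents that add atoms: acetic anhydride, CC(=O)OC(C)=O
Why: Sc(OTf)3-catalysed acylation with an anhydride esterifies hindered tertiary alcohols at low temperature without base, which avoids base-induced loss of the new acetate across C4–C5 and epimerisation at C5, and ionisation at C4 is disfavoured because the cation would sit next to the electron-poor enone.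

**Step 11**
Reactants: 24 tert-butyl 8-[(1S,5S)-1-acetoxy-4-oxo-5-[(Z)-pent-2-enyl]cyclopent-2-en-1-yl]octanoate
Product: 25 8-[(1S,5S)-1-acetoxy-4-oxo-5-[(Z)-pent-2-enyl]cyclopent-2-en-1-yl]octanoic acid
Conditions: CF3CO2H, CH2Cl2, 0 °C → rt
Reagents that add atoms: none
Why: Acidolysis of a tert-butyl ester proceeds through the tert-butyl cation and releases isobutene, conditions under which the tertiary acetate (no accessible cation at C4), the enone and the isolated Z-alkene should persist.

**Compound list**
1 | azelaic acid (nonanedioic acid) | OC(=O)CCCCCCCC(=O)O | starting material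
2 | 9-tert-butoxy-9-oxononanoic acid | OC(=O)CCCCCCCC(=O)OC(C)(C)C | intermediate
3 | tert-butyl 9-(imidazol-1-yl)-9-oxononanoate (not isolated) | O=C(CCCCCCCC(=O)OC(C)(C)C)n1ccnc1 | intermediate
4 | tert-butyl 9-[methoxy(methyl)amino]-9-oxononanoate | CON(C)C(=O)CCCCCCCC(=O)OC(C)(C)C | intermediate
5 | bromomagnesium alkoxide of tert-butyl 9-hydroxy-9-[methoxy(methyl)amino]undec-10-enoate (not isolated) | CON(C)C(O[Mg]Br)(C=C)CCCCCCCC(=O)OC(C)(C)C | intermediate
6 | tert-butyl 9-oxoundec-10-enoate | C=CC(=O)CCCCCCCC(=O)OC(C)(C)C | intermediate
7 | methoxyallene (1-methoxypropa-1,2-diene) | COC=C=C | starting material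
8 | 1-lithio-1-methoxypropa-1,2-diene (not isolated) | COC([Li])=C=C | intermediate
9 | tert-butyl(1-methoxypropa-1,2-dien-1-yl)dimethylsilane | COC(=C=C)[Si](C)(C)C(C)(C)C | intermediate
10 | 2-isopropyl-5-methylcyclohexyl 4-methylbenzenesulfinate, menthyl p-toluenesulfinate (one enantiomer of the crystalline diastereomer; its stereocentres, and the sulfur of the sulfoxides made from it, are left unspecified in the SMILES) | CC1CCC(C(C1)OS(=O)c2ccc(C)cc2)C(C)C | starting material
11 | tert-butyl(3-lithio-1-methoxypropa-1,2-dien-1-yl)dimethylsilane (not isolated) | COC(=C=C[Li])[Si](C)(C)C(C)(C)C | intermediate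
12 | tert-butyl{1-methoxy-3-[(4-methylphenyl)sulfinyl]propa-1,2-dien-1-yl}dimethylsilane (both allene-axis epimers) | COC(=C=CS(=O)c1ccc(C)cc1)[Si](C)(C)C(C)(C)C | intermediate
13 | (E)-1-[tert-butyl(dimethyl)silyl]-3-[(4-methylphenyl)sulfinyl]prop-2-en-1-one | CC(C)(C)[Si](C)(C)C(=O)/C=C/S(=O)c1ccc(C)cc1 | intermediate
14 | ethyllithium | [Li]CC | starting material
15 | acetylene | C#C | starting material
16 | lithium diethylcuprate, LiCuEt2 (not isolated) | [Li+].CC[Cu-]CC | intermediate
17 | lithium di[(Z)-but-1-enyl]cuprate (solution, used directly) | [Li+].CC/C=C\[Cu-]/C=C\CC | intermediate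
18 | lithium (9Z,12Z)-1-tert-butoxy-1-oxopentadeca-9,12-dien-9-olate (not isolated) | [Li+].CC/C=C\C/C=C(\[O-])CCCCCCCC(=O)OC(C)(C)C | intermediate
19 | lithium salt of tert-butyl (12Z)-10-{(2E)-1-[tert-butyl(dimethyl)silyl]-1-oxido-3-[(4-methylphenyl)sulfinyl]prop-2-en-1-yl}-9-oxopentadec-12-enoate, C10 configured as C5 of 21 (not isolated) | [Li+].CC/C=C\C[C@@H](C(=O)CCCCCCCC(=O)OC(C)(C)C)C([O-])([Si](C)(C)C(C)(C)C)/C=C/S(=O)c1ccc(C)cc1 | intermediate
20 | lithium salt of the Brook-rearranged allyl anion, tert-butyl (12Z)-10-{1-[tert-butyl(dimethyl)silyloxy]-3-[(4-methylphenyl)sulfinyl]prop-1-en-3-id-1-yl}-9-oxopentadec-12-enoate (not isolated) | [Li+].CC/C=C\C[C@@H](C(=O)CCCCCCCC(=O)OC(C)(C)C)/C(O[Si](C)(C)C(C)(C)C)=C\[CH-]S(=O)c1ccc(C)cc1 | intermediate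
21 | tert-butyl 8-[(1R,2S,5S)-4-[tert-butyl(dimethyl)silyloxy]-1-hydroxy-2-[(4-methylphenyl)sulfinyl]-5-[(Z)-pent-2-enyl]cyclopent-3-en-1-yl]octanoate (hydroxyl, sulfinyl and pentenyl on one face, ester chain on the other) | CC/C=C\C[C@@H]1C(O[Si](C)(C)C(C)(C)C)=C[C@H](S(=O)c2ccc(C)cc2)[C@]1(CCCCCCCC(=O)OC(C)(C)C)O | intermediate
22 | tetrabutylammonium enolate of the desilylated ketone from 21 (not isolated) | CCCC[N+](CCCC)(CCCC)CCCC.CC/C=C\C[C@@H]1C([O-])=C[C@H](S(=O)c2ccc(C)cc2)[C@]1(CCCCCCCC(=O)OC(C)(C)C)O | intermediate
23 | tert-butyl 8-[(1S,5S)-1-hydroxy-4-oxo-5-[(Z)-pent-2-enyl]cyclopent-2-en-1-yl]octanoate | CC/C=C\C[C@@H]1C(=O)C=C[C@]1(CCCCCCCC(=O)OC(C)(C)C)O | intermediate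
24 | tert-butyl 8-[(1S,5S)-1-acetoxy-4-oxo-5-[(Z)-pent-2-enyl]cyclopent-2-en-1-yl]octanoate | CC/C=C\C[C@@H]1C(=O)C=C[C@]1(CCCCCCCC(=O)OC(C)(C)C)OC(C)=O | intermediate
25 | 8-[(1S,5S)-1-acetoxy-4-oxo-5-[(Z)-pent-2-enyl]cyclopent-2-en-1-yl]octanoic acid (CNP0348716.1) | CC/C=C\C[C@@H]1C(=O)C=C[C@]1(CCCCCCCC(=O)O)OC(C)=O | target

**Step count**
Total: 11 steps. Longest linear sequence: 7 steps (steps 1–3 then 8–11, or equally steps 4–6 then 8–11).

**Steps most likely to fail**

Step 8. The enolate may attack the sulfinyl enone in a conjugate sense with loss of sulfenate. The allyl anion may be quenched by proton transfer from the acidic C5–H before it closes. The sulfinyl group may give poor facial selectivity, so that the separation of diastereomers costs much of the material. The fallback uses known chemistry, sets out from 6, 17 and 9, and returns at 23. The cuprate addition to 6 is run in the presence of Me3SiCl to give the isolable silyl enol ether tert-butyl (9Z,12Z)-9-(trimethylsilyloxy)pentadeca-9,12-dienoate F1. In parallel, 9 is lithiated with n-BuLi and sulfenylated with PhSSPh to tert-butyl[1-methoxy-3-(phenylsulfanyl)propa-1,2-dien-1-yl]dimethylsilane F2. Aqueous H2SO4 in THF then gives (E)-1-[tert-butyl(dimethyl)silyl]-3-(phenylsulfanyl)prop-2-en-1-one F3, the thioether acylsilane for which the annulation with ketone lithium enolates is an established reaction type. MeLi in THF cleaves F1 to the copper-free lithium enolate 18, which with F3 at −78 → −30 °C should give racemic tert-butyl 8-[4-[tert-butyl(dimethyl)silyloxy]-1-hydroxy-5-[(Z)-pent-2-enyl]-2-(phenylsulfanyl)cyclopent-3-en-1-yl]octanoate F4. Bu4NF then removes the silyl group and benzenethiol to give racemic tert-butyl 8-[(1S*,5S*)-1-hydroxy-4-oxo-5-[(Z)-pent-2-enyl]cyclopent-2-en-1-yl]octanoate F5. Its enantiomers are separated by preparative HPLC on a chiral stationary phase, and the (1S,5S) enantiomer is 23.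

Step 5. The product is more acidic than the allene and may be deprotonated by the incoming lithioallene. The ambident anion may react at the silyl-bearing terminus. Exchange at sulfur may erode the configurational purity. The fallback sets out from 9 and returns at 13, forming the S–C bond at the sulfide level and creating the stereogenic sulfur by oxidation. Lithiated 9 is sulfenylated with di-p-tolyl disulfide to tert-butyl[1-methoxy-3-(4-methylphenylsulfanyl)propa-1,2-dien-1-yl]dimethylsilane F6. Acid hydrolysis gives (E)-1-[tert-butyl(dimethyl)silyl]-3-(4-methylphenylsulfanyl)prop-2-en-1-one F7, a vinylogous thioester that should equilibrate to the E geometry in the acid. Kagan–Modena sulfoxidation (Ti(OiPr)4, diethyl tartrate, H2O, cumene hydroperoxide, CH2Cl2, −20 °C) should then give 13. The tartrate enantiomer is chosen for the sulfur configuration that step 8 needs, on the premise that the aryl group plays the large-group role, and the enantiomeric purity is raised by recrystallisation if needed.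

Step 10. Acylation of the hindered tertiary hydroxyl may be slow, and the β-acetoxy ketone once formed may lose acetic acid across C4–C5 or epimerise at C5. The fallback sets out from 6, 17 and 13 and returns at 24, moving the acetylation to a stage without an enolisable ketone. The lithium alkoxide that ends the cascade of step 8 is acetylated in the flask with Ac2O at −30 °C before work-up. This gives tert-butyl 8-[(1R,2S,5S)-1-acetoxy-4-[tert-butyl(dimethyl)silyloxy]-2-[(4-methylphenyl)sulfinyl]-5-[(Z)-pent-2-enyl]cyclopent-3-en-1-yl]octanoate F8. Bu4NF buffered with AcOH in THF at −20 °C then unveils the enone and gives 24 directly.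

**Further compounds**
F1 | step 8 | tert-butyl (9Z,12Z)-9-(trimethylsilyloxy)pentadeca-9,12-dienoate | CC/C=C\C/C=C(\O[Si](C)(C)C)CCCCCCCC(=O)OC(C)(C)C
F2 | step 8 | tert-butyl[1-methoxy-3-(phenylsulfanyl)propa-1,2-dien-1-yl]dimethylsilane | COC(=C=CSc1ccccc1)[Si](C)(C)C(C)(C)C
F3 | step 8 | (E)-1-[tert-butyl(dimethyl)silyl]-3-(phenylsulfanyl)prop-2-en-1-one | CC(C)(C)[Si](C)(C)C(=O)/C=C/Sc1ccccc1
F4 | step 8 | racemic tert-butyl 8-[4-[tert-butyl(dimethyl)silyloxy]-1-hydroxy-5-[(Z)-pent-2-enyl]-2-(phenylsulfanyl)cyclopent-3-en-1-yl]octanoate (hydroxyl cis to pentenyl, both enantiomers) | CC/C=C\C[C@@H]1C(O[Si](C)(C)C(C)(C)C)=CC(Sc2ccccc2)[C@]1(CCCCCCCC(=O)OC(C)(C)C)O.CC/C=C\C[C@H]1C(O[Si](C)(C)C(C)(C)C)=CC(Sc2ccccc2)[C@@]1(CCCCCCCC(=O)OC(C)(C)C)O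
F5 | step 8 | racemic tert-butyl 8-[(1S*,5S*)-1-hydroxy-4-oxo-5-[(Z)-pent-2-enyl]cyclopent-2-en-1-yl]octanoate (both enantiomers) | CC/C=C\C[C@@H]1C(=O)C=C[C@]1(CCCCCCCC(=O)OC(C)(C)C)O.CC/C=C\C[C@H]1C(=O)C=C[C@@]1(CCCCCCCC(=O)OC(C)(C)C)O
F6 | step 5 | tert-butyl[1-methoxy-3-(4-methylphenylsulfanyl)propa-1,2-dien-1-yl]dimethylsilane | COC(=C=CSc1ccc(C)cc1)[Si](C)(C)C(C)(C)C
F7 | step 5 | (E)-1-[tert-butyl(dimethyl)silyl]-3-(4-methylphenylsulfanyl)prop-2-en-1-one | CC(C)(C)[Si](C)(C)C(=O)/C=C/Sc1ccc(C)cc1
F8 | step 10 | tert-butyl 8-[(1R,2S,5S)-1-acetoxy-4-[tert-butyl(dimethyl)silyloxy]-2-[(4-methylphenyl)sulfinyl]-5-[(Z)-pent-2-enyl]cyclopent-3-en-1-yl]octanoate | CC/C=C\C[C@@H]1C(O[Si](C)(C)C(C)(C)C)=C[C@H](S(=O)c2ccc(C)cc2)[C@]1(CCCCCCCC(=O)OC(C)(C)C)OC(C)=O
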